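Slowness comes first: the winter run, holding half the free enzyme of the autumn run, stands at 15% target after 5.00 h, where the autumn run stands at 30%. I want to know how the same charges end when they go in differently.

| setting | autumn | winter | alpha | eta | epsilon | gamma | zeta |
|---|---|---|---|---|---|---|---|
| starting material | 10 mM | 10 mM | 10 mM (in portions, 2, over 20 h) | 10 mM | 10 mM | 10 mM (fed, over 20 h) | 10 mM |
| second substrate | 50 mM | 50 mM | 50.0 mM | 50.0 mM (fed, over 20 h) | 50.0 mM (fed, over 2.0 h) | 50.0 mM | 50.0 mM |
| capture agent | 0.20 mM | 0.20 mM | 0.200 mM | 0.200 mM | 0.200 mM | 0.200 mM | 0.200 mM |
| free enzyme | 10 µM | 5 µM | 10 µM | 10 µM | 10 µM | 10 µM | 10 µM |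
| remark | run made earlier | run made earlier | first portion at the start, last at 20 h | all else is in the flask from the start; the feed brings no volume worth counting | all else is in the flask from the start; the feed brings no volume worth counting | all else is in the flask from the start; the feed brings no volume worth counting | everything together at the start |
| time |  |  | 25 h | 25 h | 25 h | 25 h | 25 h |

| autumn: time / h | autumn: target / % | winter: time / h | winter: target / % |
|---|---|---|---|
| 5.00 | 30 | 0.417 | 2 |
| 10.0 | 43 | 1.33 | 6 |
| 15.0 | 48 | 2.50 | 9 |
| 20.0 | 49 | 4.00 | 14 |
| 25.0 | 49 | 5.00 | 15 |

(each reading ± 1.5 percentage points)

* the flask that comes out highest in amount of target, in percent of the starting material charged, or "all alike" when all lie within 1.5 percentage points (alpha / eta / epsilon / gamma / zeta / all alike)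
* target at the end, in percent of the starting material charged, alpha
* target at the end, in percent of the starting material charged, eta
* target at the end, in percent of the starting material charged, epsilon
* target at the end, in percent of the starting material charged, gamma
* target at the end, in percent of the starting material charged, zeta



My first estimate is a turnover budget: the autumn run levels off at 49%, or 490 turnovers per enzyme, and every recipe spends the same budget. The objection is that the two runs cannot tell turnovers from hours, because at 5.00 h both enzymes have done equal turnovers. So I bet on the reading that separates the flasks: a rate dying on the clock.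

The autumn run gives a decay constant of 0.189 h⁻¹. The early winter reading, doubled for the enzyme, gives a fresh rate of 0.902 mM h⁻¹. Dividing the rate by the decay constant removes time and leaves 4.76 mM. I call this the reach, the target still to be made from a given moment, taken as that moment's rate over the decay constant. It lies near the autumn plateau of 4.90 mM, but that early reading carries a scatter of 1.5 percentage points, so the reach is rough.

In gamma, the feed of 0.500 mM h⁻¹ is slower than the fresh rate, so it sets the pace until the dying rate falls to it at 3.12 h. The reach of that moment then brings the total to 4.20 mM, or 42.0%. In alpha, the first portion exceeds the reach, and when the last portion arrives at 20 h the reach has shrunk to 0.108 mM, hardly any of that portion. The reach at the start already counts that late share, so I reckon alpha near 47.6%. The two runs share one charge of second substrate, so the reach says nothing about feeding it.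

The forecast reasons otherwise: “I take a fixed turnover budget as the simplest reading”. It gives 49% for alpha, 49% for eta, 49% for epsilon, 48% for gamma and 49% for zeta, with all alike as the highest. On gamma it parts from my figure.

The flasks give 33.3% for alpha, 55.6% for eta, 50.4% for epsilon, 42.4% for gamma and 49.4% for zeta, so eta comes highest.

    starting material + free enzyme ⇌ first complex (K = 150 L mol⁻¹, k = 35.2 L mol⁻¹ s⁻¹)
    first complex → loaded enzyme + first product (k = 1.02 s⁻¹)
    second substrate + loaded enzyme ⇌ second complex (K = 24.5 L mol⁻¹, k = 82.4 L mol⁻¹ s⁻¹)
    second complex → free enzyme + target (k = 0.0452 s⁻¹)
    capture agent + first complex → trapped intermediate (k = 0.904 L mol⁻¹ s⁻¹)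
    2 second substrate → homo dimer (k = 4.57 × 10⁻⁴ L mol⁻¹ s⁻¹)
    target ⇌ isomer of the product (K = 2.20, k = 1.55 × 10⁻⁵ s⁻¹)

My gamma figure stands close to the result, but alpha falls short of the reach, with 33.3% target, 29.1% isomer of the product and 37.5% starting material left at 25.0 h. The neighbouring flask is alpha with 6.0 mM of starting material. Its first portion lies under the reach, and the late reach of 0.108 mM is 3.59% of its last portion, so I reckon 51.8% target. It gives 40.0% target and 31.2% isomer of the product, with 28.7% starting material left.

The data stem from a simulated flask for an exercise; noise was put on by code.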